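A direct plan would join two finished rings by SNAr of phenol A2 (3-allyloxy-2-hydroxy-5-methylbenzaldehyde) on fluoro keto ester A1 (methyl 6-fluoro-2-methoxy-3-(3-methylbutanoyl)benzoate) to give diaryl ether A3.
It would then reduce the aldehyde, reduce the ketone enantioselectively and deprotect.
Its weakest steps would be:
- the SNAr union, because the di-ortho-substituted, formyl-conjugated phenoxide would be a poor nucleophile while base and heat would threaten the enolisable ketone and the ester;
- the reduction of the aldehyde beside the aryl ketone, a pure chemoselectivity problem that would add a step without adding complexity;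
- the late enantioselective reduction of the ortho-substituted aryl ketone on the full diaryl ether, which would depend on finding a matching catalyst or enzyme for a bulky substrate.

The new route does not join two finished arenes; it builds ring A around the ether oxygen. Ring A carries its oxygens at C2 and C6 with the carboxyl carbon C1 between them and the side chain at C3 next to the C2 oxygen, which is exactly the pattern that a vinylketene–ynol ether benzannulation lays down. Ring B therefore enters as an aryl ethynyl ether, and a Danheiser benzannulation with the vinylketene from an L-leucic-acid-derived diazoketone forms C1–C2, C5–C6 and C2–C3 of ring A in one operation, with the stereocentre already in place. No SNAr union, no aldehyde-versus-ketone reduction and no late asymmetric reduction remain.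

Key step: step 10

Remark: both starting materials are taken as purchasable, the hydroxy ester as the (S)-enantiomer; ring A is numbered as in the target acid (C1 carboxyl carbon, C2 OMe, C3 side chain, C6 ether oxygen). TBS = tert-butyldimethylsilyl, TIPS = triisopropylsilyl, ArB = 2-[(TBSO)methyl]-4-methyl-6-(TIPSO)phenyl.

Step 1
Reactants: 1 methyl (2S)-2-hydroxy-4-methylpentanoate
Product: 2 methyl (2S)-2-[(tert-butyldimethylsilyl)oxy]-4-methylpentanoate
Conditions: TBSCl (1.2 equiv), imidazole (2.0 equiv), DMF, 0 °C → rt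
Reagents that add atoms: tert-butyldimethylsilyl chloride, CC(C)(C)[Si](C)(C)Cl
Why: Silyl ether formation caps the secondary hydroxyl without touching the chiral-pool (S)-centre, which becomes the carbinol carbon of the target.

Step 2
Reactants: 2 methyl (2S)-2-[(tert-butyldimethylsilyl)oxy]-4-methylpentanoate
Product: 3 (2S)-2-[(tert-butyldimethylsilyl)oxy]-4-methylpentanal
Conditions: i-Bu2AlH (1.1 equiv), CH2Cl2, −78 °C; MeOH, then aq. potassium sodium tartrate
Reagents that add atoms: none
Why: Partial hydride reduction of the ester stops at the aluminium hemiacetal at −78 °C and releases the α-silyloxy aldehyde on work-up; it should be used at once to avoid epimerisation.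

Step 3
Reactants: 3 (2S)-2-[(tert-butyldimethylsilyl)oxy]-4-methylpentanal
Product: 4 (3E,5S)-5-[(tert-butyldimethylsilyl)oxy]-7-methyloct-3-en-2-one
Conditions: Ph3P=CHC(O)CH3 (1.3 equiv), toluene, 60 °C
Reagents that add atoms: 1-(triphenylphosphoranylidene)propan-2-one, CC(=O)C=P(c1ccccc1)(c1ccccc1)c1ccccc1
Why: Wittig olefination with a stabilised acyl ylide should give the (E)-enone under neutral conditions that leave the adjacent stereocentre intact.

Step 4
Reactants: 4 (3E,5S)-5-[(tert-butyldimethylsilyl)oxy]-7-methyloct-3-en-2-one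
Product: 6 (3E,5S)-5-[(tert-butyldimethylsilyl)oxy]-1-diazo-7-methyloct-3-en-2-one, via trifluoroacetyl diketone 5 (not isolated)
Conditions: LiN(SiMe3)2 (1.1 equiv), THF, −78 °C; CF3CO2CH2CF3 (1.2 equiv), −78 °C; then MsN3 (1.5 equiv), Et3N (1.5 equiv), H2O (1 equiv), MeCN, rt
Reagents that add atoms: methanesulfonyl azide, CS(=O)(=O)N=[N+]=[N-]
Why: Detrifluoroacetylative diazo transfer: the kinetic enolate of the methyl group (not the γ-position that bears the stereocentre) is trifluoroacetylated, and the activated diketone takes the diazo group from MsN3 with loss of the trifluoroacetyl group.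

Step 5
Reactants: 7 2-hydroxy-3-(hydroxymethyl)-5-methylbenzaldehyde
Product: 8 3-{[(tert-butyldimethylsilyl)oxy]methyl}-2-hydroxy-5-methylbenzaldehyde
Conditions: TBSCl (1.05 equiv), imidazole (2.0 equiv), CH2Cl2, 0 °C
Reagents that add atoms: tert-butyldimethylsilyl chloride, CC(C)(C)[Si](C)(C)Cl
Why: Chemoselective silylation of the primary benzylic alcohol, since the phenol is hindered and held in a hydrogen bond to the formyl group.

Step 6
Reactants: 8 3-{[(tert-butyldimethylsilyl)oxy]methyl}-2-hydroxy-5-methylbenzaldehyde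
Product: 9 3-{[(tert-butyldimethylsilyl)oxy]methyl}-2-{[(E)-1,2-dichloroethenyl]oxy}-5-methylbenzaldehyde
Conditions: Cl2C=CHCl (2.0 equiv), K2CO3 (2.0 equiv), DMF, 70 °C
Reagents that add atoms: trichloroethylene, ClC=C(Cl)Cl
Why: Base forms dichloroacetylene from trichloroethylene in situ and the phenoxide adds to it in anti fashion (nucleophilic addition to a haloalkyne), which fixes the oxygen that will carry ring A as an (E)-dichlorovinyl ether.

Step 7
Reactants: 9 3-{[(tert-butyldimethylsilyl)oxy]methyl}-2-{[(E)-1,2-dichloroethenyl]oxy}-5-methylbenzaldehyde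
Product: 11 3-{[(tert-butyldimethylsilyl)oxy]methyl}-2-{[(E)-1,2-dichloroethenyl]oxy}-5-methylphenol, via aryl formate 10 (not isolated)
Conditions: mCPBA (1.5 equiv), CH2Cl2, 0 °C → rt; then MeOH, Et3N (0.2 equiv), 0 °C
Reagents that add atoms: 3-chloroperoxybenzoic acid, OOC(=O)c1cccc(Cl)c1
Why: Baeyer–Villiger (Dakin-type) oxidation in which the aryl group, activated by the ortho oxygen, should migrate in preference to hydrogen, the electron-poor dichloroalkene being inert to the peracid; mild methanolysis of the formate then gives the second catechol oxygen already differentiated from the first.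

Step 8
Reactants: 11 3-{[(tert-butyldimethylsilyl)oxy]methyl}-2-{[(E)-1,2-dichloroethenyl]oxy}-5-methylphenol
Product: 12 tert-butyl[(2-{[(E)-1,2-dichloroethenyl]oxy}-5-methyl-3-[(triisopropylsilyl)oxy]phenyl)methoxy]dimethylsilane
Conditions: TIPSCl (1.2 equiv), imidazole (2.5 equiv), DMF, rt
Reagents that add atoms: triisopropylsilyl chloride, CC(C)[Si](Cl)(C(C)C)C(C)C
Why: Silylation of the unhindered phenol gives a robust aryl TIPS ether that cannot migrate, because the neighbouring oxygen is blocked, and that withstands the organolithium and carbonate steps ahead.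

Step 9
Reactants: 12 tert-butyl[(2-{[(E)-1,2-dichloroethenyl]oxy}-5-methyl-3-[(triisopropylsilyl)oxy]phenyl)methoxy]dimethylsilane
Product: 15 tert-butyl({2-(ethynyloxy)-5-methyl-3-[(triisopropylsilyl)oxy]phenyl}methoxy)dimethylsilane (ArB–O–C≡CH), via chloroalkyne 13 (not isolated), via lithium acetylide 14 (not isolated)
Conditions: n-BuLi (2.3 equiv), THF, −78 → −40 °C; MeOH, −78 °C
Reagents that add atoms: none
Why: Elimination followed by halogen–lithium exchange: n-BuLi removes the vinylic proton, chloride leaves to give the chloroalkyne, a second equivalent exchanges the remaining chlorine, and protonation of the acetylide gives the terminal aryl ynol ether.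

Step 10
Reactants: 6 (3E,5S)-5-[(tert-butyldimethylsilyl)oxy]-1-diazo-7-methyloct-3-en-2-one; 15 tert-butyl({2-(ethynyloxy)-5-methyl-3-[(triisopropylsilyl)oxy]phenyl}methoxy)dimethylsilane
Product: 20 5-(ArB-oxy)-2-[(1S)-1-(TBSO)-3-methylbutyl]phenol, via vinylketene 16 (not isolated), via vinylcyclobutenone 17 (not isolated), via dienylketene 18 (not isolated), via cyclohexadienone 19 (not isolated)
Conditions: 6 (1.3 equiv), 15 (1.0 equiv), hν (300 nm), ClCH2CH2Cl, rt; then 80 °C
Reagents that add atoms: none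
Why: Danheiser benzannulation in its photochemical Wolff variant: light expels N2 from 6 and 1,2-shift of the alkenyl group gives the (E)-vinylketene 16, whose electrophilic carbonyl carbon is attacked by the nucleophilic CH terminus of ynol ether 15 in a regiospecific [2+2] cycloaddition to cyclobutenone 17. On warming, 17 opens by a 4π-electrocyclic reaction to dienylketene 18, ring A closes by a 6π-electrocyclic reaction and cyclohexadienone 19 tautomerises to phenol 20. The closest known reaction type is the benzannulation of α,β-unsaturated α′-diazoketones with alkoxy- and siloxyalkynes. Ring A is thus closed by cycloaddition (C1–C2 and C5–C6) followed by 6π-electrocyclisation (C2–C3), the four-membered ring of 17 being only a relay, so OH at C2, H at C1, the aryloxy group at C6 and the side chain at C3 are placed by the mechanism alone. No stereocentre is created (the sp3 centres of 17 and 19 vanish on aromatisation), and the (S)-silyloxy centre is a spectator because it is not enolisable and the E-alkene keeps its C–H out of reach of a [1,5]-hydrogen shift to the ketene. The step needs the ketene to be captured by the alkyne rather than by itself or by the product, which the polarised ynol ether (its oxygen twisted out of conjugation with the di-ortho-substituted ring B, and unable to undergo retro-ene loss on heating) and the hindered phenol of 20 should secure.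

Step 11
Reactants: 20 5-(ArB-oxy)-2-[(1S)-1-(TBSO)-3-methylbutyl]phenol
Product: 21 4-(ArB-oxy)-2-methoxy-1-[(1S)-1-(TBSO)-3-methylbutyl]benzene
Conditions: MeI (3 equiv), K2CO3 (2 equiv), acetone, 50 °C
Reagents that add atoms: iodomethane, CI
Why: Williamson O-methylation of the only free phenol (SN2 on MeI); the alkyl TBS and aryl TIPS ethers should be stable to K2CO3 in dry acetone.

Step 12
Reactants: 21 4-(ArB-oxy)-2-methoxy-1-[(1S)-1-(TBSO)-3-methylbutyl]benzene
Product: 23 6-(ArB-oxy)-2-methoxy-3-[(1S)-1-(TBSO)-3-methylbutyl]benzoic acid, via aryllithium 22 (not isolated)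
Conditions: n-BuLi (1.4 equiv), THF, 0 °C, 1.5 h; CO2 (g), −78 °C → rt; cold 0.5 M HCl to pH 3
Reagents that add atoms: carbon dioxide, O=C=O
Why: Directed ortho-metalation: C1–H lies between the methoxy and aryloxy oxygens, which both coordinate lithium and acidify it, so lithiation there and carboxylation should give the benzoic acid directly, the silyl ethers being poor directing groups.

Step 13
Reactants: 23 6-(ArB-oxy)-2-methoxy-3-[(1S)-1-(TBSO)-3-methylbutyl]benzoic acid
Product: 24 6-[2-hydroxy-6-(hydroxymethyl)-4-methylphenoxy]-3-[(1S)-1-hydroxy-3-methylbutyl]-2-methoxybenzoic acid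
Conditions: Bu4NF (5 equiv), THF, rt → 40 °C; aq. citric acid to pH 4
Reagents that add atoms: none
Why: Fluoride-mediated desilylation removes the three silyl ethers in one operation under non-acidic conditions, so the electron-rich benzylic (S)-carbinol cannot ionise and should keep its configuration.

**Compound list**
1 | methyl (2S)-2-hydroxy-4-methylpentanoate | CC(C)C[C@H](O)C(=O)OC | starting material
2 | methyl (2S)-2-[(tert-butyldimethylsilyl)oxy]-4-methylpentanoate | CC(C)C[C@H](O[Si](C)(C)C(C)(C)C)C(=O)OC | intermediate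
3 | (2S)-2-[(tert-butyldimethylsilyl)oxy]-4-methylpentanal | CC(C)C[C@H](O[Si](C)(C)C(C)(C)C)C=O | intermediate
4 | (3E,5S)-5-[(tert-butyldimethylsilyl)oxy]-7-methyloct-3-en-2-one | CC(C)C[C@H](O[Si](C)(C)C(C)(C)C)/C=C/C(C)=O | intermediate
5 | (5E,7S)-7-[(tert-butyldimethylsilyl)oxy]-1,1,1-trifluoro-9-methyldec-5-ene-2,4-dione | CC(C)C[C@H](O[Si](C)(C)C(C)(C)C)/C=C/C(=O)CC(=O)C(F)(F)F | intermediate
6 | (3E,5S)-5-[(tert-butyldimethylsilyl)oxy]-1-diazo-7-methyloct-3-en-2-one | CC(C)C[C@H](O[Si](C)(C)C(C)(C)C)/C=C/C(=O)C=[N+]=[N-] | intermediate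
7 | 2-hydroxy-3-(hydroxymethyl)-5-methylbenzaldehyde | Cc1cc(CO)c(O)c(C=O)c1 | starting material
8 | 3-{[(tert-butyldimethylsilyl)oxy]methyl}-2-hydroxy-5-methylbenzaldehyde | Cc1cc(CO[Si](C)(C)C(C)(C)C)c(O)c(C=O)c1 | intermediate
9 | 3-{[(tert-butyldimethylsilyl)oxy]methyl}-2-{[(E)-1,2-dichloroethenyl]oxy}-5-methylbenzaldehyde | Cc1cc(CO[Si](C)(C)C(C)(C)C)c(O/C(Cl)=C\Cl)c(C=O)c1 | intermediate
10 | 3-{[(tert-butyldimethylsilyl)oxy]methyl}-2-{[(E)-1,2-dichloroethenyl]oxy}-5-methylphenyl formate | Cc1cc(CO[Si](C)(C)C(C)(C)C)c(O/C(Cl)=C\Cl)c(OC=O)c1 | intermediate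
11 | 3-{[(tert-butyldimethylsilyl)oxy]methyl}-2-{[(E)-1,2-dichloroethenyl]oxy}-5-methylphenol | Cc1cc(CO[Si](C)(C)C(C)(C)C)c(O/C(Cl)=C\Cl)c(O)c1 | intermediate
12 | tert-butyl[(2-{[(E)-1,2-dichloroethenyl]oxy}-5-methyl-3-[(triisopropylsilyl)oxy]phenyl)methoxy]dimethylsilane | Cc1cc(CO[Si](C)(C)C(C)(C)C)c(O/C(Cl)=C\Cl)c(O[Si](C(C)C)(C(C)C)C(C)C)c1 | intermediate
13 | tert-butyl({2-[(chloroethynyl)oxy]-5-methyl-3-[(triisopropylsilyl)oxy]phenyl}methoxy)dimethylsilane | Cc1cc(CO[Si](C)(C)C(C)(C)C)c(OC#CCl)c(O[Si](C(C)C)(C(C)C)C(C)C)c1 | intermediate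
14 | lithium acetylide of 15 (ArB–O–C≡C–Li) | Cc1cc(CO[Si](C)(C)C(C)(C)C)c(OC#C[Li])c(O[Si](C(C)C)(C(C)C)C(C)C)c1 | intermediate
15 | tert-butyl({2-(ethynyloxy)-5-methyl-3-[(triisopropylsilyl)oxy]phenyl}methoxy)dimethylsilane | Cc1cc(CO[Si](C)(C)C(C)(C)C)c(OC#C)c(O[Si](C(C)C)(C(C)C)C(C)C)c1 | intermediate
16 | (3E,5S)-5-[(tert-butyldimethylsilyl)oxy]-7-methylocta-1,3-dien-1-one (vinylketene) | CC(C)C[C@H](O[Si](C)(C)C(C)(C)C)/C=C/C=C=O | intermediate
17 | 3-(ArB-oxy)-4-[(1E,3S)-3-(TBSO)-5-methylhex-1-en-1-yl]cyclobut-2-en-1-one (mixture at C4) | CC(C)C[C@H](O[Si](C)(C)C(C)(C)C)/C=C/C1C(=O)C=C1Oc1c(CO[Si](C)(C)C(C)(C)C)cc(C)cc1O[Si](C(C)C)(C(C)C)C(C)C | intermediate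
18 | (3E,5E,7S)-3-(ArB-oxy)-7-(TBSO)-9-methyldeca-1,3,5-trien-1-one (dienylketene) | CC(C)C[C@H](O[Si](C)(C)C(C)(C)C)/C=C/C=C(/Oc1c(CO[Si](C)(C)C(C)(C)C)cc(C)cc1O[Si](C(C)C)(C(C)C)C(C)C)C=C=O | intermediate
19 | 3-(ArB-oxy)-6-[(1S)-1-(TBSO)-3-methylbutyl]cyclohexa-2,4-dien-1-one (mixture at C6) | CC(C)C[C@H](O[Si](C)(C)C(C)(C)C)C1C=CC(Oc2c(CO[Si](C)(C)C(C)(C)C)cc(C)cc2O[Si](C(C)C)(C(C)C)C(C)C)=CC1=O | intermediate
20 | 5-(ArB-oxy)-2-[(1S)-1-(TBSO)-3-methylbutyl]phenol | CC(C)C[C@H](O[Si](C)(C)C(C)(C)C)c1ccc(Oc2c(CO[Si](C)(C)C(C)(C)C)cc(C)cc2O[Si](C(C)C)(C(C)C)C(C)C)cc1O | intermediate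
21 | 4-(ArB-oxy)-2-methoxy-1-[(1S)-1-(TBSO)-3-methylbutyl]benzene | CC(C)C[C@H](O[Si](C)(C)C(C)(C)C)c1ccc(Oc2c(CO[Si](C)(C)C(C)(C)C)cc(C)cc2O[Si](C(C)C)(C(C)C)C(C)C)cc1OC | intermediate
22 | {6-(ArB-oxy)-2-methoxy-3-[(1S)-1-(TBSO)-3-methylbutyl]phenyl}lithium | CC(C)C[C@H](O[Si](C)(C)C(C)(C)C)c1ccc(Oc2c(CO[Si](C)(C)C(C)(C)C)cc(C)cc2O[Si](C(C)C)(C(C)C)C(C)C)c([Li])c1OC | intermediate
23 | 6-(ArB-oxy)-2-methoxy-3-[(1S)-1-(TBSO)-3-methylbutyl]benzoic acid | CC(C)C[C@H](O[Si](C)(C)C(C)(C)C)c1ccc(Oc2c(CO[Si](C)(C)C(C)(C)C)cc(C)cc2O[Si](C(C)C)(C(C)C)C(C)C)c(C(=O)O)c1OC | intermediate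
24 | 6-[2-hydroxy-6-(hydroxymethyl)-4-methylphenoxy]-3-[(1S)-1-hydroxy-3-methylbutyl]-2-methoxybenzoic acid | COc1c([C@@H](O)CC(C)C)ccc(Oc2c(O)cc(C)cc2CO)c1C(=O)O | target

**Totals**
Total step count: 13. Longest linear sequence: 9 steps (7 to 24, steps 5 to 13).

**Steps most likely to fail**

1. Step 10. The vinylketene could be lost to dimerisation or to acylation of the product phenol before the aryl ynol ether captures it. The ynol ether or the product could also be degraded by light. Photochemical E/Z isomerisation of the enone would open a [1,5]-hydrogen shift that erodes the stereocentre. Fallback: the ketene would be generated thermally, in the dark and at low stationary concentration. Setting out from diazoketone 6, a PhCO2Ag/Et3N-promoted Wolff rearrangement in aqueous THF would give (3E,5S)-5-[(tert-butyldimethylsilyl)oxy]-7-methyloct-3-enoic acid F1. 1-Chloro-N,N,2-trimethylprop-1-en-1-amine in CH2Cl2 would convert it under neutral conditions into (3E,5S)-5-[(tert-butyldimethylsilyl)oxy]-7-methyloct-3-enoyl chloride F2. Slow addition of F2 to Et3N and ynol ether 15 in toluene (rt, then 80 °C) would form the same vinylketene 16 by dehydrohalogenation, pass through 17 to 19 and come back to the route at phenol 20.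

2. Step 12. Lithiation could stray to ring B or to a benzylic position, or the base could attack the aryl silyl ether. Fallback: the carboxyl carbon would be brought in through the free phenol. Setting out from phenol 20, magnesium-mediated ortho-formylation (MgCl2, Et3N, paraformaldehyde, MeCN, reflux) can only reach C1, the single free ortho position, and would give 6-(ArB-oxy)-2-hydroxy-3-[(1S)-1-(TBSO)-3-methylbutyl]benzaldehyde F3. O-Methylation (MeI, K2CO3, acetone) would give 6-(ArB-oxy)-2-methoxy-3-[(1S)-1-(TBSO)-3-methylbutyl]benzaldehyde F4. Pinnick oxidation (NaClO2, NaH2PO4, 2-methylbut-2-ene, t-BuOH/H2O) would return to the route at acid 23.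

3. Step 7. Hydride rather than aryl migration (over-oxidation to the benzoic acid), attack of the peracid on the chloro enol ether, or cyclisation of the freed phenoxide onto the vinyl ether could compete. Fallback: the oxygen would be installed before the vinyl ether. Setting out from aldehyde 8, a Dakin oxidation (H2O2, aq. NaOH, THF, 0 °C), reliable for a free ortho-hydroxybenzaldehyde, would give 3-{[(tert-butyldimethylsilyl)oxy]methyl}-5-methylbenzene-1,2-diol F5. One equivalent of TIPSCl with imidazole would silylate the less hindered hydroxyl, remote from the CH2OTBS group, to give 2-{[(tert-butyldimethylsilyl)oxy]methyl}-4-methyl-6-[(triisopropylsilyl)oxy]phenol F6. Vinylation of F6 (KH, then trichloroethylene, THF, −40 °C → rt, kept cold to suppress silyl migration between the catechol oxygens) would return to the route at 12.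

**Further compounds**
F1 | step 10 | (3E,5S)-5-[(tert-butyldimethylsilyl)oxy]-7-methyloct-3-enoic acid | CC(C)C[C@H](O[Si](C)(C)C(C)(C)C)/C=C/CC(=O)O
F2 | step 10 | (3E,5S)-5-[(tert-butyldimethylsilyl)oxy]-7-methyloct-3-enoyl chloride | CC(C)C[C@H](O[Si](C)(C)C(C)(C)C)/C=C/CC(=O)Cl
F3 | step 12 | 6-(ArB-oxy)-2-hydroxy-3-[(1S)-1-(TBSO)-3-methylbutyl]benzaldehyde | CC(C)C[C@H](O[Si](C)(C)C(C)(C)C)c1ccc(Oc2c(CO[Si](C)(C)C(C)(C)C)cc(C)cc2O[Si](C(C)C)(C(C)C)C(C)C)c(C=O)c1O
F4 | step 12 | 6-(ArB-oxy)-2-methoxy-3-[(1S)-1-(TBSO)-3-methylbutyl]benzaldehyde | CC(C)C[C@H](O[Si](C)(C)C(C)(C)C)c1ccc(Oc2c(CO[Si](C)(C)C(C)(C)C)cc(C)cc2O[Si](C(C)C)(C(C)C)C(C)C)c(C=O)c1OC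
F5 | step 7 | 3-{[(tert-butyldimethylsilyl)oxy]methyl}-5-methylbenzene-1,2-diol | Cc1cc(CO[Si](C)(C)C(C)(C)C)c(O)c(O)c1
F6 | step 7 | 2-{[(tert-butyldimethylsilyl)oxy]methyl}-4-methyl-6-[(triisopropylsilyl)oxy]phenol | Cc1cc(CO[Si](C)(C)C(C)(C)C)c(O)c(O[Si](C(C)C)(C(C)C)C(C)C)c1
A1 | direct plan | methyl 6-fluoro-2-methoxy-3-(3-methylbutanoyl)benzoate | COC(=O)c1c(F)ccc(C(=O)CC(C)C)c1OC
A2 | direct plan | 3-(allyloxy)-2-hydroxy-5-methylbenzaldehyde | C=CCOc1cc(C)cc(C=O)c1O
A3 | direct plan | methyl 6-[2-(allyloxy)-6-formyl-4-methylphenoxy]-2-methoxy-3-(3-methylbutanoyl)benzoate | COC(=O)c1c(Oc2c(OCC=C)cc(C)cc2C=O)ccc(C(=O)CC(C)C)c1OC
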